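**Plan**

- Rings: A = the methoxy/hydroxy ring, B = the meta-phenylene, C = the catechol-derived ring, D = the para-phenylene. Retrosynthetic cuts, in order: (a) the diaryl ether bond between the ring C oxygen meta to its bridge and C4 of ring D, which opens the 18-membered ring; (b) the ring A–CH2 bond of the A–D bridge; (c) the ring B–CH2 bond of the B–C bridge; (d) the ring A O–ring B bond.
- Forward order: A–O–B ether (Chan–Lam), ring A phenol from the formyl group (Baeyer–Villiger) and benzylation, B–C bibenzyl (B-alkyl Suzuki at C–I), A–D bridge as a ketone (α-arylation at C–Br), macrocyclization, deoxygenation, debenzylation.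
- Enabling feature: the ring D carbon to be bonded is para to the benzylic carbon of the two-carbon bridge to ring A. Held at the ketone oxidation level, that carbon makes ring D a 4-fluorobenzoyl unit open to SNAr only at the required carbon. Ring C is a catechol whose oxygen para to its bridge is blocked as a benzyl ether.
- Helpers and their removal: the TIPS group is consumed in the key step, the ketone oxygen leaves in step 9, the benzyl ethers in step 10.
- Stereochemistry: the target has no stereocenter and no double bond of defined geometry, so nothing has to be set.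
- Remark: compounds 1, 2, 7 and 12 are taken as catalogue compounds.

Key step: step 8

**Route**

Step 1
Reactants: 1 2-bromo-3-hydroxy-4-methoxybenzaldehyde (2-bromoisovanillin); 2 (3-iodophenyl)boronic acid
Product: 3 2-bromo-3-(3-iodophenoxy)-4-methoxybenzaldehyde
Conditions: Cu(OAc)2 (2 equiv), pyridine (5 equiv), 4 Å MS, CH2Cl2, dry air, rt
Reagents that add atoms: none
Why: Chan–Lam oxidative O-arylation with divalent copper couples phenols that carry two ortho substituents at room temperature and should leave the aldehyde and both carbon–halogen bonds untouched.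

Step 2
Reactants: 3 2-bromo-3-(3-iodophenoxy)-4-methoxybenzaldehyde
Product: 5 2-bromo-3-(3-iodophenoxy)-4-methoxyphenol, via aryl formate 4 (not isolated)
Conditions: mCPBA (1.3 equiv), CH2Cl2, 0 °C to rt; aq. NaHCO3 wash; then K2CO3 (cat.), MeOH, rt
Reagents that add atoms: mCPBA, OOC(=O)c1cccc(Cl)c1
Why: In this Baeyer–Villiger (Dakin-type) oxidation the aryl group, made electron-rich by the methoxy group para to the formyl carbon, should migrate to oxygen, and mild methanolysis of the formate frees the phenol.

Step 3
Reactants: 5 2-bromo-3-(3-iodophenoxy)-4-methoxyphenol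
Product: 6 1-(benzyloxy)-2-bromo-3-(3-iodophenoxy)-4-methoxybenzene
Conditions: BnBr, K2CO3, DMF, rt
Reagents that add atoms: benzyl bromide, BrCc1ccccc1
Why: Williamson etherification of the phenoxide with a benzylic bromide protects the ring A oxygen as an ether that lasts until the final hydrogenolysis.

Step 4
Reactants: 7 4-(benzyloxy)-3-hydroxybenzaldehyde
Product: 8 4-(benzyloxy)-3-[(triisopropylsilyl)oxy]benzaldehyde
Conditions: TIPSCl, imidazole, DMF, rt
Reagents that add atoms: triisopropylsilyl chloride, CC(C)[Si](Cl)(C(C)C)C(C)C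
Why: Imidazole-promoted silylation gives a bulky aryl silyl ether that should survive the basic steps 5 to 7 and be cleaved by fluoride exactly when the phenoxide is needed.

Step 5
Reactants: 8 4-(benzyloxy)-3-[(triisopropylsilyl)oxy]benzaldehyde
Product: 9 1-(benzyloxy)-4-ethenyl-2-[(triisopropylsilyl)oxy]benzene
Conditions: Ph3PCH3Br, KOtBu, THF, 0 °C; then 8, 0 °C to rt
Reagents that add atoms: methyltriphenylphosphonium bromide, C[P+](c1ccccc1)(c1ccccc1)c1ccccc1.[Br-]
Why: Wittig methylenation with the preformed, non-stabilized ylide converts the aldehyde into the styrene without touching the silyl or benzyl ether.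

Step 6
Reactants: 9 1-(benzyloxy)-4-ethenyl-2-[(triisopropylsilyl)oxy]benzene; 6 1-(benzyloxy)-2-bromo-3-(3-iodophenoxy)-4-methoxybenzene
Product: 11 1-(benzyloxy)-3-(3-{2-[4-(benzyloxy)-3-(triisopropylsilyloxy)phenyl]ethyl}phenoxy)-2-bromo-4-methoxybenzene, via B-alkyl-9-BBN borane 10 (not isolated)
Conditions: 9, 9-BBN dimer, THF, 0 °C to rt; then 6, Pd(dppf)Cl2 (5 mol%), K3PO4 (3 M aq.), DMF, rt
Reagents that add atoms: 9-borabicyclo[3.3.1]nonane (9-BBN), B1C2CCCC1CCC2 (boron and bicycle stay only in intermediate 10; product 11 keeps one hydrogen from it)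
Why: Anti-Markovnikov hydroboration of the styrene followed by B-alkyl Suzuki–Miyaura coupling builds the saturated bibenzyl directly, and zerovalent palladium should insert into the unhindered C–I bond of ring B at room temperature far faster than into the C–Br bond of ring A that is flanked by two oxygens.

Step 7
Reactants: 11 1-(benzyloxy)-3-(3-{2-[4-(benzyloxy)-3-(triisopropylsilyloxy)phenyl]ethyl}phenoxy)-2-bromo-4-methoxybenzene; 12 1-(4-fluorophenyl)ethan-1-one (4'-fluoroacetophenone)
Product: 13 2-[6-(benzyloxy)-2-(3-{2-[4-(benzyloxy)-3-(triisopropylsilyloxy)phenyl]ethyl}phenoxy)-3-methoxyphenyl]-1-(4-fluorophenyl)ethan-1-one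
Conditions: Pd2(dba)3 (2.5 mol%), XPhos (10 mol%), K3PO4 (2.5 equiv), 12 (2 equiv), toluene, 100 °C
Reagents that add atoms: none
Why: Palladium-catalysed α-arylation of a methyl ketone (Buchwald–Hartwig type) with a bulky dialkylbiarylphosphine should allow oxidative addition at the doubly ortho-substituted bromide, the mild phosphate base spares the silyl ether and the C–F bond, and the more acidic product stays as its enolate, which resists a second arylation.

Step 8
Reactants: 13 2-[6-(benzyloxy)-2-(3-{2-[4-(benzyloxy)-3-(triisopropylsilyloxy)phenyl]ethyl}phenoxy)-3-methoxyphenyl]-1-(4-fluorophenyl)ethan-1-one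
Product: 15 macrocyclic ketone (the 18-membered bis(diaryl ether) ring of the target with benzyl ethers on the ring A and ring C oxygens and C=O at the bridge carbon on ring D), via cesium phenoxide 14 (not isolated)
Conditions: CsF (3 equiv), DMSO, 100 °C, argon; 13 added by syringe pump to 0.002 M final concentration
Reagents that add atoms: cesium fluoride, [Cs+].[F-] (supplies only the cesium counter-ion of intermediate 14; no atom of it remains in 15)
Why: Fluoride strips the TIPS group from the ring C oxygen to give cesium phenoxide 14, whose oxygen adds to C4 of the 4-fluorobenzoyl ring D to form a Meisenheimer anion delocalized into the para ketone, and loss of fluoride gives the diaryl ether and returns the fluoride that desilylates the next molecule. The closest known reaction type is the intramolecular SNAr macroetherification of carbonyl- or nitro-activated fluoroarenes, combined with the CsF-mediated desilylative SNAr of aryl silyl ethers. The one ring closed is the 18-membered macrocycle, formed end to end by addition–elimination at an sp2 carbon under high dilution, and no stereocenter arises. On the electrophile the step needs site selectivity, secured because the ring D C–F bond is the only carbon–halogen bond para to a carbonyl group; on the nucleophile it needs regioselectivity between the catechol oxygens, secured because the oxygen para to the ring C bridge and the ring A oxygen are benzyl ethers, so only the oxygen meta to the bridge can become a phenoxide. Ring closure should be favoured over oligomerization by slow addition into hot dilute CsF, and enolization of the ketone stays reversible and harmless because no base stronger than phenoxide and fluoride is present and air is excluded.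

Step 9
Reactants: 15 macrocyclic ketone
Product: 16 macrocyclic bis(benzyl ether) (the target with both phenols as benzyl ethers)
Conditions: Et3SiH (5 equiv), TFA/CH2Cl2 (1:2), 0 °C to rt
Reagents that add atoms: none
Why: Ionic hydrogenation (Kursanov–Parnes reduction) should take the aryl ketone to the methylene group through a benzylic cation stabilized by the para aryloxy group, under conditions that aryl benzyl ethers and diaryl ethers tolerate.

Step 10
Reactants: 16 macrocyclic bis(benzyl ether)
Product: 17 target, CNP0179896.0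
Conditions: H2 (1 atm), Pd/C (10 wt%), EtOAc/MeOH, rt
Reagents that add atoms: none
Why: Catalytic hydrogenolysis cleaves both benzyl ethers and should leave the diaryl ethers, the methyl ether and the saturated bridges unchanged.

**Compound list**

1 | 2-bromo-3-hydroxy-4-methoxybenzaldehyde | COc1ccc(C=O)c(Br)c1O | starting material
2 | (3-iodophenyl)boronic acid | OB(O)c1cccc(I)c1 | starting material
3 | 2-bromo-3-(3-iodophenoxy)-4-methoxybenzaldehyde | COc1ccc(C=O)c(Br)c1Oc1cccc(I)c1 | intermediate
4 | 2-bromo-3-(3-iodophenoxy)-4-methoxyphenyl formate | COc1ccc(OC=O)c(Br)c1Oc1cccc(I)c1 | intermediate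
5 | 2-bromo-3-(3-iodophenoxy)-4-methoxyphenol | COc1ccc(O)c(Br)c1Oc1cccc(I)c1 | intermediate
6 | 1-(benzyloxy)-2-bromo-3-(3-iodophenoxy)-4-methoxybenzene | COc1ccc(OCc2ccccc2)c(Br)c1Oc1cccc(I)c1 | intermediate
7 | 4-(benzyloxy)-3-hydroxybenzaldehyde | O=Cc1ccc(OCc2ccccc2)c(O)c1 | starting material
8 | 4-(benzyloxy)-3-[(triisopropylsilyl)oxy]benzaldehyde | O=Cc1ccc(OCc2ccccc2)c(O[Si](C(C)C)(C(C)C)C(C)C)c1 | intermediate
9 | 1-(benzyloxy)-4-ethenyl-2-[(triisopropylsilyl)oxy]benzene | C=Cc1ccc(OCc2ccccc2)c(O[Si](C(C)C)(C(C)C)C(C)C)c1 | intermediate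
10 | 9-{2-[4-(benzyloxy)-3-(triisopropylsilyloxy)phenyl]ethyl}-9-borabicyclo[3.3.1]nonane | CC(C)[Si](Oc1cc(CCB2C3CCCC2CCC3)ccc1OCc1ccccc1)(C(C)C)C(C)C | intermediate
11 | 1-(benzyloxy)-3-(3-{2-[4-(benzyloxy)-3-(triisopropylsilyloxy)phenyl]ethyl}phenoxy)-2-bromo-4-methoxybenzene | COc1ccc(OCc2ccccc2)c(Br)c1Oc1cccc(CCc2ccc(OCc3ccccc3)c(O[Si](C(C)C)(C(C)C)C(C)C)c2)c1 | intermediate
12 | 1-(4-fluorophenyl)ethan-1-one | CC(=O)c1ccc(F)cc1 | starting material
13 | 2-[6-(benzyloxy)-2-(3-{2-[4-(benzyloxy)-3-(triisopropylsilyloxy)phenyl]ethyl}phenoxy)-3-methoxyphenyl]-1-(4-fluorophenyl)ethan-1-one | COc1ccc(OCc2ccccc2)c(CC(=O)c2ccc(F)cc2)c1Oc1cccc(CCc2ccc(OCc3ccccc3)c(O[Si](C(C)C)(C(C)C)C(C)C)c2)c1 | intermediate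
14 | cesium 2-(benzyloxy)-5-{2-[3-(3-(benzyloxy)-2-[2-(4-fluorophenyl)-2-oxoethyl]-6-methoxyphenoxy)phenyl]ethyl}phenoxide | COc1ccc(OCc2ccccc2)c(CC(=O)c2ccc(F)cc2)c1Oc1cccc(CCc2ccc(OCc3ccccc3)c([O-])c2)c1.[Cs+] | intermediate
15 | macrocyclic ketone: 18-membered ring of the target, benzyl ethers on the ring A and ring C oxygens, C=O at the bridge carbon on ring D | COc1ccc(OCc3ccccc3)c2c1Oc1cccc(c1)CCc1ccc(OCc3ccccc3)c(c1)Oc1ccc(cc1)C(=O)C2 | intermediate
16 | macrocyclic bis(benzyl ether) of the target | COc1ccc(OCc3ccccc3)c2c1Oc1cccc(c1)CCc1ccc(OCc3ccccc3)c(c1)Oc1ccc(cc1)CC2 | intermediate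
17 | CNP0179896.0 | COc1ccc(O)c2c1Oc1cccc(c1)CCc1ccc(O)c(c1)Oc1ccc(cc1)CC2 | target

**Count**

Total steps: 10. Longest linear sequence: 8 (steps 1, 2, 3, 6, 7, 8, 9, 10).

**Steps most likely to fail**

Step 8. Intermolecular etherification may outrun ring closure, and enolization of the ketone next to ring D by phenoxide or fluoride may switch off the activation of the C–F bond. The fallback closes the same O–C bond by copper catalysis on an unactivated bromide. It sets out from 11 and comes back at 16, so step 9 falls away.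
- Bromine–lithium exchange on 11 (n-BuLi, THF, −78 °C) gives [2-(benzyloxy)-6-(3-{2-[4-(benzyloxy)-3-(triisopropylsilyloxy)phenyl]ethyl}phenoxy)-5-methoxyphenyl]lithium F1.
- Quenching with DMF gives 6-(benzyloxy)-2-(3-{2-[4-(benzyloxy)-3-(triisopropylsilyloxy)phenyl]ethyl}phenoxy)-3-methoxybenzaldehyde F2.
- Wittig olefination with the ylide from (4-bromobenzyl)triphenylphosphonium bromide (KOtBu, THF) gives the 4-bromostilbene F3 as an E/Z mixture.
- Diimide reduction (TsNHNH2, NaOAc, aqueous DME, reflux) saturates the double bond without touching the C–Br bond or the benzyl ethers and gives the bibenzyl bromide F4.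
- TBAF in THF frees the phenol F5.
- Intramolecular Ullmann etherification (CuI, N,N-dimethylglycine, Cs2CO3, dioxane, 100 °C, high dilution) then gives 16.

Step 7. Oxidative addition at the C–Br bond between two oxygens may be slow, and intramolecular C–H arylation of ring B or of the benzyl group, or hydrodebromination, may take over. The fallback builds the ketone without palladium and sets out from 11 and comes back at 13.
- The aryllithium F1 and the aldehyde F2 are made from 11 as above.
- Condensation of F2 with tosylhydrazide (MeOH, rt) gives the (E)-N-tosylhydrazone F6.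
- Heating F6 with 4-fluorobenzaldehyde and K2CO3 in dioxane at 110 °C releases the aryldiazomethane F7 (Bamford–Stevens).
- F7 adds to the aldehyde and, after hydride shift and loss of nitrogen (Buchner–Curtius–Schlotterbeck homologation), gives 13.

Step 1. O-arylation of the phenol flanked by bromine and methoxy may be slow, so that protodeboronation and homocoupling of the boronic acid consume the partner. The fallback sets out from 1 and comes back at 3. It is an Ullmann etherification of 1 with 1,3-diiodobenzene in excess (CuI, N,N-dimethylglycine, Cs2CO3, dioxane, 90 °C). The excess of the diiodide holds the reaction at the mono-ether, and the C–I bond should react ahead of the C–Br bond of 1.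

**Further compounds**

F1 | step 8 | [2-(benzyloxy)-6-(3-{2-[4-(benzyloxy)-3-(triisopropylsilyloxy)phenyl]ethyl}phenoxy)-5-methoxyphenyl]lithium | COc1ccc(OCc2ccccc2)c([Li])c1Oc1cccc(CCc2ccc(OCc3ccccc3)c(O[Si](C(C)C)(C(C)C)C(C)C)c2)c1
F2 | step 8 | 6-(benzyloxy)-2-(3-{2-[4-(benzyloxy)-3-(triisopropylsilyloxy)phenyl]ethyl}phenoxy)-3-methoxybenzaldehyde | COc1ccc(OCc2ccccc2)c(C=O)c1Oc1cccc(CCc2ccc(OCc3ccccc3)c(O[Si](C(C)C)(C(C)C)C(C)C)c2)c1
F3 | step 8 | 1-(benzyloxy)-3-(3-{2-[4-(benzyloxy)-3-(triisopropylsilyloxy)phenyl]ethyl}phenoxy)-2-[2-(4-bromophenyl)ethenyl]-4-methoxybenzene (E/Z mixture) | COc1ccc(OCc2ccccc2)c(C=Cc2ccc(Br)cc2)c1Oc1cccc(CCc2ccc(OCc3ccccc3)c(O[Si](C(C)C)(C(C)C)C(C)C)c2)c1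
F4 | step 8 | 1-(benzyloxy)-3-(3-{2-[4-(benzyloxy)-3-(triisopropylsilyloxy)phenyl]ethyl}phenoxy)-2-[2-(4-bromophenyl)ethyl]-4-methoxybenzene | COc1ccc(OCc2ccccc2)c(CCc2ccc(Br)cc2)c1Oc1cccc(CCc2ccc(OCc3ccccc3)c(O[Si](C(C)C)(C(C)C)C(C)C)c2)c1
F5 | step 8 | 2-(benzyloxy)-5-{2-[3-(3-(benzyloxy)-2-[2-(4-bromophenyl)ethyl]-6-methoxyphenoxy)phenyl]ethyl}phenol | COc1ccc(OCc2ccccc2)c(CCc2ccc(Br)cc2)c1Oc1cccc(CCc2ccc(OCc3ccccc3)c(O)c2)c1
F6 | step 7 | (E)-N-tosylhydrazone of aldehyde F2 | COc1ccc(OCc2ccccc2)c(/C=N/NS(=O)(=O)c2ccc(C)cc2)c1Oc1cccc(CCc2ccc(OCc3ccccc3)c(O[Si](C(C)C)(C(C)C)C(C)C)c2)c1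
F7 | step 7 | aryldiazomethane from F6 | COc1ccc(OCc2ccccc2)c(C=[N+]=[N-])c1Oc1cccc(CCc2ccc(OCc3ccccc3)c(O[Si](C(C)C)(C(C)C)C(C)C)c2)c1
F0 | step 1 | none | none
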